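The reading comes at 4.0 min, well after the first seconds in which Sbt goes over to Sdp and some Prd under Kat, so what I need is where the share s = Prd/(Prd + Sdp) stands by then.

| flask | Sbt | Kat | remark | time |
|---|---|---|---|---|
| zeta | 3 M | 7.3 mM | run made earlier |  |
| beta | 3 M | 69 mM | run made earlier |  |
| noon | 3.0 M | 10 mM |  | 4.0 min |
| dawn | 3.0 M | 20 mM |  | 4.0 min |
| winter | 3.0 M | 40 mM |  | 4.0 min |
| midnight | 3.0 M | 80 mM |  | 4.0 min |

- zeta (time / s: Prd / %, Sdp / %): 10.0: 2.0, 89.8; 20.0: 2.9, 93.3; 30.0: 3.9, 92.9; 60.0: 5.4, 91.3; 120: 6.6, 89.9
- beta (time / s: Prd / %, Sdp / %): 10.0: 2.3, 97.1; 20.0: 3.7, 96.4; 30.0: 4.4, 95.6; 60.0: 6.0, 93.4; 120: 7.2, 92.0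

(readings scatter by 0.3 percentage points)

- the numbers in the tables scatter by 0.3 percentage points (one standard deviation)
- the share counts what is present at the end, not what went on to other products
- "hardly changes" means that all values lie within two and a half points (for a concentration: within two and a half percent of the largest)

* share of Prd in all that became Prd or Sdp for noon, dawn, winter, midnight, in this order
* the shape of the row from first to last (hardly changes / rises all the way / falls all the way / rises, then falls / falls, then rises)

The beta run, with Kat at 69 mM, reads s = 6.04% at 60.0 s and 7.26% at 120 s. I take s to start near zero and its gap to a final value to shrink by a fixed factor in equal times, so the fractional gap at the later reading is the square of that at the earlier one. Using the last reading as a first final value gives 7.47%, putting that back gives 7.54%, and the rounds end at 7.57%, which I call the end share g, the value s approaches under that rule.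

The second way uses other readings: the zeta run, with Kat at 7.3 mM, reads 5.58% and 6.84% at the same times, which gives g = 7.20%. The two part by 0.37 percentage points, while one reading scatters by 0.3 points, so the parting is of the size of the scatter. Zeta's Prd and Sdp sum to 91.8% at 10.0 s against 99.4% in beta, so its clock starts late, but under my rule a late start raises g, so the lateness does not account for zeta's lower value and I put the parting down to scatter. I keep beta's value, since the beta run, with the higher sum at that first reading, fits the early start my rule assumes better.

The half-life of the gap reads 26.0 s in beta and 27.9 s in zeta, although beta holds ten times the Kat, so I treat the rise as untied to Kat. At 4.0 min, much longer than that half-life, the fractional gap is 0.168%, so my reckoning puts noon, dawn, winter and midnight at g, a row that hardly changes.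

The forecast gives 7.7%, 7.8%, 7.9% and 8%, a row that hardly changes, holding that “Prd hardly depends on Kat”.

The flasks give 7.66%, 7.66%, 7.66% and 7.67%, a row that hardly changes.

    Sbt + Kat ⇌ Sbt.Kat, settled at all times (K = 0.140 M⁻¹)
    Prd → Sdp2 (k = 1.70 × 10⁻⁵ s⁻¹)
    Sdp + Kat ⇌ Sbt + Kat, rate k3*[Kat]*[Sdp] forward; the back reaction follows from the equilibrium constant (k = 0.320 M⁻¹ s⁻¹)
    Prd ⇌ Sdp (K = 12.0, k = 0.0220 s⁻¹)
    Kat → Zet (k = 0.130 s⁻¹)
    Sbt + Kat ⇌ Prd + Kat, rate k6*[Sbt]*[Kat] forward; the back reaction follows from the equilibrium constant (K = 17.0, k = 0.520 M⁻¹ s⁻¹)

In noon, Prd and Sdp relax towards each other with a half-life of 0.485 min, short against the 4.0 min of reading. The noon reading finds the share under thermodynamic control, and the conversion of Kat into Zet makes no difference to it. Multiplying g by what left Sbt gives 7.49% Prd for noon, which holds 7.58%. For midnight, the same product is 7.53%, and that flask holds 7.63%.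

The earlier runs and the new flask were generated by integration with constants of no real substance; scatter was added.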